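**Leftover first.** Electrophile must be left over in this flask. It is charged with less protonated nucleophile (0.950 M) than electrophile (1.0 M), and nucleophile can also go to its self-condensation product. The open question is how fast the approach runs.

electrophile 1.0 M; free base 0.800 M; protonated nucleophile 0.950 M; time 4.0 h

- part of the electrophile that has reacted at 4.0 h
- share of the unused nucleophile that is free and not bound as protonated nucleophile, at 4.0 h

    nucleophile + acid set free ⇌ protonated nucleophile, settled at all times (K1 = 4900 L mol⁻¹)
    target → over-reaction product (k2 = 5.1 × 10⁻⁶ s⁻¹)
    2 nucleophile → self-condensation product (k3 = 0.0014 L mol⁻¹ s⁻¹)
    acid set free + free base ⇌ salt of the base, settled at all times (K4 = 2200 L mol⁻¹)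
    electrophile + nucleophile → acid set free + target (k5 = 1.4 × 10⁻⁴ L mol⁻¹ s⁻¹)

**Two amounts.** Free base takes acid from protonated nucleophile, with the exchange constant 0.449, the ratio of the two balances. Solving this exchange for the charges gives my starting free nucleophile, 0.349 M. Against it I set 0.0500 M, the crossover level: the free nucleophile at which self-condensation and the main step consume nucleophile equally, with electrophile as charged. The ratio of the two, a selectivity factor, is 6.98. So self-condensation consumes nucleophile faster than the main step at the start. My reckoning stops there, with no figure for the conversion.

**The forecast.** It gives 14.3% reacted (range 12.5% to 16.5%) and 6.3% free (range 5.2% to 7.5%), holding that “self-condensation consumes nucleophile several times faster than the electrophile does”.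

**The flask.** The simulation gives 14.2% reacted and 6.29% free, both inside those ranges. In this flask free nucleophile stands at 0.0520 M after 2.00 h, close to the crossover level, and at 0.0264 M after 4.00 h, less than that level. By then self-condensation has cost 2.72 nucleophile per electrophile reacted.

**Less base.** In the neighbour flask with 0.20 M of free base, all else as charged before, the same exchange gives 0.143 M, or 2.86 crossover levels, so I expect a smaller cost. The computed neighbour flask reaches 6.36% reacted at a cost of 1.24 nucleophile per electrophile reacted, less than the 2.72 of the first flask.

The numbers were drawn at random within sensible limits; no experiment stands behind them.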